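The route rests on disconnecting the O1–C8a aryl ether bond of ring C in the upper epiafzelechin unit. Ring A, whose C5, C7 and C8a oxygens are mutually meta, is mapped onto 1,3,5-trifluorobenzene: two fluorines become benzyloxy groups, the third directs metalation at C4a and then serves as leaving group. In the key step the C2 alkoxide of an acyclic syn-1,2-diol monoether displaces this C8a fluorine (intramolecular SNAr), closing the pyran ring with retention at C2 and C3, so the syn relationship becomes the 2,3-cis flavan. The benzylated flavan is C4-activated and coupled twice (4β→8) onto a 4'-O-methylepigallocatechin unit made the same way, the second time with a C8 bromine cap; hydrogenolysis follows.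

Key step: step 6

Remark: the target is read as epiafzelechin-(4β→8)-epiafzelechin-(4β→8)-4'-O-methylepigallocatechin (all three flavan units 2R,3R and 2,3-cis, both interflavan bonds 3,4-trans); [4-(benzyloxy)phenyl]magnesium bromide is taken as the commercial THF solution.

Step 1
Reactants: 1 1,3,5-trifluorobenzene
Product: 2 1,3-bis(benzyloxy)-5-fluorobenzene
Conditions: BnOH (2.1 equiv), NaH (2.2 equiv), NMP, 0 → 80 °C
Reagents that add atoms: benzyl alcohol, OCc1ccccc1
Why: Twofold nucleophilic aromatic substitution (SNAr) by sodium benzyloxide; each fluorine is activated inductively by its two meta substituents and the third displacement on the dialkoxy fluoroarene is far slower, so the reaction should stop at 2.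

Step 2
Reactants: 2 1,3-bis(benzyloxy)-5-fluorobenzene; 3 methyl (2R)-oxirane-2-carboxylate (methyl (R)-glycidate)
Product: 6 methyl (2R)-3-[2,4-bis(benzyloxy)-6-fluorophenyl]-2-hydroxypropanoate, via aryllithium 4 (not isolated), via arylmagnesium bromide 5 (not isolated)
Conditions: n-BuLi, THF, −78 °C; MgBr2·OEt2, −78 → −40 °C; CuI (10 mol %), 3, −40 → −20 °C; H2O work-up
Reagents that add atoms: none
Why: Directed ortho-metalation at the C–H flanked by fluorine and benzyloxy (the most acidic site), Li→Mg exchange and CuI-catalysed Grignard opening of the glycidate at its unsubstituted C3, which leaves the (R) stereocenter untouched.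

Step 3
Reactants: 6 methyl (2R)-3-[2,4-bis(benzyloxy)-6-fluorophenyl]-2-hydroxypropanoate
Product: 7 methyl (2R)-2-(benzyloxy)-3-[2,4-bis(benzyloxy)-6-fluorophenyl]propanoate
Conditions: BnBr, Ag2O, CH2Cl2, rt, dark
Reagents that add atoms: benzyl bromide, BrCc1ccccc1
Why: Ag2O-promoted Williamson etherification, which is not basic enough to enolize the α-alkoxy ester, so the stereocenter should be kept and the aryl fluoride is not attacked.

Step 4
Reactants: 7 methyl (2R)-2-(benzyloxy)-3-[2,4-bis(benzyloxy)-6-fluorophenyl]propanoate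
Product: 8 (2R)-2-(benzyloxy)-3-[2,4-bis(benzyloxy)-6-fluorophenyl]propanal
Conditions: i-Bu2AlH (1.1 equiv), CH2Cl2, −78 °C; aq. potassium sodium tartrate
Reagents that add atoms: none
Why: Partial ester reduction with i-Bu2AlH: the chelated tetrahedral aluminium hemiacetal survives at −78 °C and collapses to the aldehyde only on work-up, and the configurationally labile aldehyde is used at once.

Step 5
Reactants: 8 (2R)-2-(benzyloxy)-3-[2,4-bis(benzyloxy)-6-fluorophenyl]propanal; 9 [4-(benzyloxy)phenyl]magnesium bromide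
Product: 10 (1R,2R)-2-(benzyloxy)-3-[2,4-bis(benzyloxy)-6-fluorophenyl]-1-[4-(benzyloxy)phenyl]propan-1-ol
Conditions: MgBr2·OEt2, CH2Cl2, −78 °C; then 9 (THF solution) added slowly, −78 °C; H2O work-up
Reagents that add atoms: none
Why: Chelation-controlled Grignard addition (Cram chelate model): magnesium bridges the carbonyl and α-benzyloxy oxygens and the aryl group enters from the side of the α-hydrogen, so the existing (R) center sets the new carbinol center as (R), i.e. the syn-1,2-diol monoether.

Step 6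
Reactants: 10 (1R,2R)-2-(benzyloxy)-3-[2,4-bis(benzyloxy)-6-fluorophenyl]-1-[4-(benzyloxy)phenyl]propan-1-ol
Product: 12 (2R,3R)-3,5,7-tris(benzyloxy)-2-[4-(benzyloxy)phenyl]-3,4-dihydro-2H-chromene (3,5,7,4'-tetra-O-benzylepiafzelechin), via potassium alkoxide 11 (not isolated)
Conditions: KH (1.5 equiv), 18-crown-6 (0.2 equiv), THF–DMPU, 0 → 70 °C
Reagents that add atoms: none
Why: Deprotonation gives alkoxide 11, which adds to the fluorine-bearing ring carbon (the future C8a) and expels fluoride by addition–elimination through a Meisenheimer-type σ-adduct (or its concerted equivalent). The closest known reaction type is the intramolecular SNAr O-arylation of fluoroarenes by alkoxides used to make chromans. Ring C closes in a formally 6-exo-trig mode at the aromatic carbon. No stereocenter is formed or touched: the C2–O and C3–O bonds stay intact, so both centers are retained and the syn relationship of 10 becomes the 2,3-cis (2R,3R) arrangement. The step needs chemoselectivity (one oxygen, one ring size, one ring carbon): only the C2 oxygen is free because the C3 oxygen is benzylated, which excludes the five-membered dihydrobenzofuran closure, and the single fluorine marks C8a. The two benzyloxy groups sit meta to that carbon (at C5 and C7), so they cannot donate into the positions that carry the negative charge (C4a, C6, C8) and assist only inductively.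

Step 7
Reactants: 12 (2R,3R)-3,5,7-tris(benzyloxy)-2-[4-(benzyloxy)phenyl]-3,4-dihydro-2H-chromene
Product: 13 (2R,3R,4S)-3,5,7-tris(benzyloxy)-2-[4-(benzyloxy)phenyl]-4-(2-ethoxyethoxy)-3,4-dihydro-2H-chromene (4β ether, 3,4-trans)
Conditions: DDQ (2 equiv), 2-ethoxyethanol (5 equiv), CH2Cl2, rt
Reagents that add atoms: 2-ethoxyethanol, CCOCCO
Why: DDQ benzylic oxidation (hydride abstraction at C4, assisted by O1 and the C5 and C7 benzyloxy groups of ring A) with trapping by the alcohol on the face opposite the C2 aryl and C3 benzyloxy groups, which should give the 3,4-trans ether; this C4 configuration is erased again on ionization in steps 12 and 13.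

Step 8
Reactants: 13 (2R,3R,4S)-3,5,7-tris(benzyloxy)-2-[4-(benzyloxy)phenyl]-4-(2-ethoxyethoxy)-3,4-dihydro-2H-chromene (the portion reserved for the upper unit)
Product: 14 (2R,3R,4S)-3,5,7-tris(benzyloxy)-2-[4-(benzyloxy)phenyl]-8-bromo-4-(2-ethoxyethoxy)-3,4-dihydro-2H-chromene
Conditions: NBS (1.05 equiv), CH2Cl2, −78 → −40 °C, dark
Reagents that add atoms: N-bromosuccinimide, O=C1CCC(=O)N1Br
Why: Electrophilic aromatic bromination of the phloroglucinol-type ring A at C8, the most nucleophilic position (flanked by O1 and the C7 benzyloxy group), which blocks the only site through which this chain-terminating unit could act as a nucleophile; the bromine is removed in step 14.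

Step 9
Reactants: 15 5-bromo-1,3-difluoro-2-methoxybenzene (4-bromo-2,6-difluoroanisole)
Product: 16 1,3-bis(benzyloxy)-5-bromo-2-methoxybenzene
Conditions: BnOH (2.5 equiv), NaH (2.6 equiv), NMP, 0 → 110 °C
Reagents that add atoms: benzyl alcohol, OCc1ccccc1
Why: Twofold SNAr by sodium benzyloxide: each fluorine is activated by the meta bromine and the meta fluorine or benzyloxy group, the flanked methoxy group is twisted out of conjugation, and fluoride leaves far faster than bromide, so the bromine should be kept for step 10.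

Step 10
Reactants: 16 1,3-bis(benzyloxy)-5-bromo-2-methoxybenzene; 8 (2R)-2-(benzyloxy)-3-[2,4-bis(benzyloxy)-6-fluorophenyl]propanal
Product: 18 (1R,2R)-2-(benzyloxy)-3-[2,4-bis(benzyloxy)-6-fluorophenyl]-1-[3,5-bis(benzyloxy)-4-methoxyphenyl]propan-1-ol, via arylmagnesium bromide 17 (not isolated)
Conditions: Mg, LiCl, THF, rt; then added to 8 and MgBr2·OEt2 in CH2Cl2, −78 °C; H2O work-up
Reagents that add atoms: none
Why: Grignard formation by magnesium insertion followed by the same chelation-controlled (Cram chelate) addition as in step 5, the (R) center of 8 setting the new carbinol center as (R).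

Step 11
Reactants: 18 (1R,2R)-2-(benzyloxy)-3-[2,4-bis(benzyloxy)-6-fluorophenyl]-1-[3,5-bis(benzyloxy)-4-methoxyphenyl]propan-1-ol
Product: 20 (2R,3R)-3,5,7-tris(benzyloxy)-2-[3,5-bis(benzyloxy)-4-methoxyphenyl]-3,4-dihydro-2H-chromene (3,5,7,3',5'-penta-O-benzyl-4'-O-methylepigallocatechin), via potassium alkoxide 19 (not isolated)
Conditions: KH (1.5 equiv), 18-crown-6 (0.2 equiv), THF–DMPU, 0 → 70 °C
Reagents that add atoms: none
Why: Intramolecular SNAr O-arylation exactly as in step 6 (ring closure by the only free alkoxide, retention at both stereocenters), which should give the 2,3-cis flavan.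

Step 12
Reactants: 13 (2R,3R,4S)-3,5,7-tris(benzyloxy)-2-[4-(benzyloxy)phenyl]-4-(2-ethoxyethoxy)-3,4-dihydro-2H-chromene; 20 3,5,7,3',5'-penta-O-benzyl-4'-O-methylepigallocatechin (3 equiv, excess recovered)
Product: 22 3,5,7,4'-tetra-O-benzylepiafzelechin-(4β→8)-3,5,7,3',5'-penta-O-benzyl-4'-O-methylepigallocatechin, via C4 benzylic cation 21 (not isolated)
Conditions: TMSOTf (0.3 equiv), CH2Cl2, 13 added slowly, −78 → −40 °C; Et3N quench
Reagents that add atoms: none
Why: Lewis-acid-promoted Friedel–Crafts alkylation: TMSOTf ionizes the C4 ether to cation 21, and C8 of 20 (flanked by O1 and the C7 benzyloxy group, more nucleophilic than C6) attacks anti to the C2 aryl and C3 benzyloxy groups, setting C4 as 4β (3,4-trans); this unit stays uncapped because its C8 is the nucleophilic site of step 13, and the excess of 20 suppresses chain growth.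

Step 13
Reactants: 14 (2R,3R,4S)-3,5,7-tris(benzyloxy)-2-[4-(benzyloxy)phenyl]-8-bromo-4-(2-ethoxyethoxy)-3,4-dihydro-2H-chromene; 22 protected dimer (1.2 equiv)
Product: 24 8-bromo-3,5,7,4'-tetra-O-benzylepiafzelechin-(4β→8)-3,5,7,4'-tetra-O-benzylepiafzelechin-(4β→8)-3,5,7,3',5'-penta-O-benzyl-4'-O-methylepigallocatechin, via C8-bromo C4 benzylic cation 23 (not isolated)
Conditions: TMSOTf (0.3 equiv), CH2Cl2, −40 °C; Et3N quench
Reagents that add atoms: none
Why: The same TMSOTf-promoted Friedel–Crafts alkylation, now through the C8-brominated cation 23, which cannot condense with itself, so the dimer need not be used in large excess; the free C8 of the upper unit of 22 is the most nucleophilic and least hindered ring A position, and attack anti to the C2 aryl and C3 benzyloxy groups sets the second 4β (3,4-trans) interflavan bond.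

Step 14
Reactants: 24 protected 8-bromo trimer
Product: 25 epiafzelechin-(4β→8)-epiafzelechin-(4β→8)-4'-O-methylepigallocatechin (CNP0146516.1)
Conditions: H2 (1 atm), Pd(OH)2/C, NaHCO3 (2 equiv), THF–MeOH–H2O, rt
Reagents that add atoms: none
Why: Catalytic hydrogenolysis of all thirteen benzyl ethers together with hydrodebromination of the C8 aryl bromide, NaHCO3 taking up the HBr so that the acid-labile interflavan bonds, the aryl methyl ether and all stereocenters should stay untouched.

Compound list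
1 | 1,3,5-trifluorobenzene | Fc1cc(F)cc(F)c1 | starting material
2 | 1,3-bis(benzyloxy)-5-fluorobenzene | Fc1cc(OCc2ccccc2)cc(OCc2ccccc2)c1 | intermediate
3 | methyl (2R)-oxirane-2-carboxylate | COC(=O)[C@H]1CO1 | starting material
4 | [2,4-bis(benzyloxy)-6-fluorophenyl]lithium | [Li]c1c(F)cc(OCc2ccccc2)cc1OCc1ccccc1 | intermediate
5 | [2,4-bis(benzyloxy)-6-fluorophenyl]magnesium bromide | Br[Mg]c1c(F)cc(OCc2ccccc2)cc1OCc1ccccc1 | intermediate
6 | methyl (2R)-3-[2,4-bis(benzyloxy)-6-fluorophenyl]-2-hydroxypropanoate | COC(=O)[C@H](O)Cc1c(F)cc(OCc2ccccc2)cc1OCc1ccccc1 | intermediate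
7 | methyl (2R)-2-(benzyloxy)-3-[2,4-bis(benzyloxy)-6-fluorophenyl]propanoate | COC(=O)[C@H](OCc1ccccc1)Cc1c(F)cc(OCc2ccccc2)cc1OCc1ccccc1 | intermediate
8 | (2R)-2-(benzyloxy)-3-[2,4-bis(benzyloxy)-6-fluorophenyl]propanal | O=C[C@H](OCc1ccccc1)Cc1c(F)cc(OCc2ccccc2)cc1OCc1ccccc1 | intermediate
9 | [4-(benzyloxy)phenyl]magnesium bromide | Br[Mg]c1ccc(OCc2ccccc2)cc1 | starting material
10 | (1R,2R)-2-(benzyloxy)-3-[2,4-bis(benzyloxy)-6-fluorophenyl]-1-[4-(benzyloxy)phenyl]propan-1-ol | O[C@H](c1ccc(OCc2ccccc2)cc1)[C@H](OCc1ccccc1)Cc1c(F)cc(OCc2ccccc2)cc1OCc1ccccc1 | intermediate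
11 | potassium alkoxide of 10 | [K+].[O-][C@H](c1ccc(OCc2ccccc2)cc1)[C@H](OCc1ccccc1)Cc1c(F)cc(OCc2ccccc2)cc1OCc1ccccc1 | intermediate
12 | (2R,3R)-3,5,7-tris(benzyloxy)-2-[4-(benzyloxy)phenyl]-3,4-dihydro-2H-chromene | C1c2c(OCc3ccccc3)cc(OCc3ccccc3)cc2O[C@H](c2ccc(OCc3ccccc3)cc2)[C@@H]1OCc1ccccc1 | intermediate
13 | (2R,3R,4S)-3,5,7-tris(benzyloxy)-2-[4-(benzyloxy)phenyl]-4-(2-ethoxyethoxy)-3,4-dihydro-2H-chromene | CCOCCO[C@H]1c2c(OCc3ccccc3)cc(OCc3ccccc3)cc2O[C@H](c2ccc(OCc3ccccc3)cc2)[C@@H]1OCc1ccccc1 | intermediate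
14 | (2R,3R,4S)-3,5,7-tris(benzyloxy)-2-[4-(benzyloxy)phenyl]-8-bromo-4-(2-ethoxyethoxy)-3,4-dihydro-2H-chromene | CCOCCO[C@H]1c2c(OCc3ccccc3)cc(OCc3ccccc3)c(Br)c2O[C@H](c2ccc(OCc3ccccc3)cc2)[C@@H]1OCc1ccccc1 | intermediate
15 | 5-bromo-1,3-difluoro-2-methoxybenzene | COc1c(F)cc(Br)cc1F | starting material
16 | 1,3-bis(benzyloxy)-5-bromo-2-methoxybenzene | COc1c(OCc2ccccc2)cc(Br)cc1OCc1ccccc1 | intermediate
17 | [3,5-bis(benzyloxy)-4-methoxyphenyl]magnesium bromide | COc1c(OCc2ccccc2)cc([Mg]Br)cc1OCc1ccccc1 | intermediate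
18 | (1R,2R)-2-(benzyloxy)-3-[2,4-bis(benzyloxy)-6-fluorophenyl]-1-[3,5-bis(benzyloxy)-4-methoxyphenyl]propan-1-ol | O[C@H](c1cc(OCc2ccccc2)c(OC)c(OCc2ccccc2)c1)[C@H](OCc1ccccc1)Cc1c(F)cc(OCc2ccccc2)cc1OCc1ccccc1 | intermediate
19 | potassium alkoxide of 18 | [K+].[O-][C@H](c1cc(OCc2ccccc2)c(OC)c(OCc2ccccc2)c1)[C@H](OCc1ccccc1)Cc1c(F)cc(OCc2ccccc2)cc1OCc1ccccc1 | intermediate
20 | (2R,3R)-3,5,7-tris(benzyloxy)-2-[3,5-bis(benzyloxy)-4-methoxyphenyl]-3,4-dihydro-2H-chromene | COc1c(OCc2ccccc2)cc([C@H]2Oc3cc(OCc4ccccc4)cc(OCc4ccccc4)c3C[C@H]2OCc2ccccc2)cc1OCc1ccccc1 | intermediate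
21 | C4 benzylic cation of the tetra-O-benzylepiafzelechin unit (triflate) | [CH+]1c2c(OCc3ccccc3)cc(OCc3ccccc3)cc2O[C@H](c2ccc(OCc3ccccc3)cc2)[C@@H]1OCc1ccccc1.[O-]S(=O)(=O)C(F)(F)F | intermediate
22 | 3,5,7,4'-tetra-O-benzylepiafzelechin-(4β→8)-3,5,7,3',5'-penta-O-benzyl-4'-O-methylepigallocatechin | COc1c(OCc7ccccc7)cc([C@H]2Oc3c(c(OCc7ccccc7)cc(OCc7ccccc7)c3[C@H]3c4c(OCc7ccccc7)cc(OCc7ccccc7)cc4O[C@H](c4ccc(OCc7ccccc7)cc4)[C@@H]3OCc7ccccc7)C[C@H]2OCc7ccccc7)cc1OCc7ccccc7 | intermediate
23 | C4 benzylic cation of the 8-bromo tetra-O-benzylepiafzelechin unit (triflate) | [CH+]1c2c(OCc3ccccc3)cc(OCc3ccccc3)c(Br)c2O[C@H](c2ccc(OCc3ccccc3)cc2)[C@@H]1OCc1ccccc1.[O-]S(=O)(=O)C(F)(F)F | intermediate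
24 | 8-bromo-3,5,7,4'-tetra-O-benzylepiafzelechin-(4β→8)-3,5,7,4'-tetra-O-benzylepiafzelechin-(4β→8)-3,5,7,3',5'-penta-O-benzyl-4'-O-methylepigallocatechin | COc1c(OCc7ccccc7)cc([C@H]2Oc3c(c(OCc7ccccc7)cc(OCc7ccccc7)c3[C@H]3c4c(OCc7ccccc7)cc(OCc7ccccc7)c([C@H]5c6c(OCc7ccccc7)cc(OCc7ccccc7)c(Br)c6O[C@H](c6ccc(OCc7ccccc7)cc6)[C@@H]5OCc7ccccc7)c4O[C@H](c4ccc(OCc7ccccc7)cc4)[C@@H]3OCc7ccccc7)C[C@H]2OCc7ccccc7)cc1OCc7ccccc7 | intermediate
25 | epiafzelechin-(4β→8)-epiafzelechin-(4β→8)-4'-O-methylepigallocatechin (CNP0146516.1) | COc1c(O)cc([C@H]2Oc3c(c(O)cc(O)c3[C@H]3c4c(O)cc(O)c([C@H]5c6c(O)cc(O)cc6O[C@H](c6ccc(O)cc6)[C@@H]5O)c4O[C@H](c4ccc(O)cc4)[C@@H]3O)C[C@H]2O)cc1O | target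

Total step count: 14. Longest linear sequence: 10 steps (steps 1, 2, 3, 4, 5, 6, 7, 8, 13, 14).

Steps most likely to fail

Step 6 (key step). The addition–elimination at an electron-rich fluoroarene may be slow, so that base-induced degradation (benzyl ether cleavage, intermolecular substitution) overtakes ring closure. The fallback sets out from 10 and returns to 12, forming the same O1–C8a bond by elimination–addition. Lithium 2,2,6,6-tetramethylpiperidide (3 equiv) in THF at −78 → 0 °C should deprotonate the hydroxyl group and the ring C–H between fluorine and benzyloxy. Loss of LiF would give the lithium alkoxide of the 3-(benzyloxy)aryne F1. Its tethered alkoxide should add to the aryne carbon remote from the benzyloxy group, the position that both the inductive effect of a 3-alkoxyaryne and the tether favour. Protonation of the resulting C8 aryllithium on work-up would give 12.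

Step 13. Reactivity and site selectivity may be lost: the hindered dimer may be attacked slowly at the C8 of its upper unit or at a C6 position, so that the ionized electrophile decomposes instead of coupling. The fallback sets out from 13 and comes back to the route at 24, reversing the order of assembly so that the nucleophile is always a monomer. Treatment of 13 with 2,6-dimethylbenzenethiol and BF3·OEt2 in CH2Cl2 at −78 °C should give (2R,3S,4S)-3,5,7-tris(benzyloxy)-2-[4-(benzyloxy)phenyl]-4-[(2,6-dimethylphenyl)sulfanyl]-3,4-dihydro-2H-chromene F2, a 4β thioether that hard Lewis acids do not ionize. BF3·OEt2-promoted coupling of 14 with F2 at −78 → −30 °C should then give the 8-bromo (4β→8) dimer that carries the 4β-(2,6-dimethylphenyl)sulfanyl group on its lower unit F3. Activation of the C4–S bond of F3 with the thiophilic salt AgBF4 in CH2Cl2 at −40 °C in the presence of an excess of 20 would give 24.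

Step 5 (the same concern applies to step 10). Facial selectivity may be poor because THF competes with the chelate and lets the non-chelated Felkin pathway through, which would give 10 mixed with its carbinol epimer. The fallback sets out from 10 obtained as such a mixture and returns to pure 10, replacing substrate control by catalyst control. Oxidation with Dess–Martin periodinane in CH2Cl2 should converge both epimers on (2R)-2-(benzyloxy)-3-[2,4-bis(benzyloxy)-6-fluorophenyl]-1-[4-(benzyloxy)phenyl]propan-1-one F4. Asymmetric transfer hydrogenation of this aryl ketone with RuCl[(S,S)-TsDPEN](p-cymene) in HCO2H–Et3N should then deliver hydride to the face that gives the (1R) carbinol 10.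

Further compounds
F1 | step 6 | lithium alkoxide of the aryne from 10 (aryne between the former C–F and adjacent C–H carbons) | [Li+].[O-][C@H](c1ccc(OCc2ccccc2)cc1)[C@H](OCc1ccccc1)CC1=C(OCc2ccccc2)C=C(OCc2ccccc2)C#C1
F2 | step 13 | (2R,3S,4S)-3,5,7-tris(benzyloxy)-2-[4-(benzyloxy)phenyl]-4-[(2,6-dimethylphenyl)sulfanyl]-3,4-dihydro-2H-chromene | Cc1cccc(C)c1S[C@H]1c2c(OCc3ccccc3)cc(OCc3ccccc3)cc2O[C@H](c2ccc(OCc3ccccc3)cc2)[C@@H]1OCc1ccccc1
F3 | step 13 | 8-bromo-3,5,7,4'-tetra-O-benzylepiafzelechin-(4β→8)-3,5,7,4'-tetra-O-benzyl-4β-[(2,6-dimethylphenyl)sulfanyl]epiafzelechin | Cc1cccc(C)c1S[C@H]1c2c(OCc7ccccc7)cc(OCc7ccccc7)c([C@H]3c4c(OCc7ccccc7)cc(OCc7ccccc7)c(Br)c4O[C@H](c4ccc(OCc7ccccc7)cc4)[C@@H]3OCc7ccccc7)c2O[C@H](c2ccc(OCc7ccccc7)cc2)[C@@H]1OCc7ccccc7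
F4 | step 5 | (2R)-2-(benzyloxy)-3-[2,4-bis(benzyloxy)-6-fluorophenyl]-1-[4-(benzyloxy)phenyl]propan-1-one | O=C(c1ccc(OCc2ccccc2)cc1)[C@H](OCc1ccccc1)Cc1c(F)cc(OCc2ccccc2)cc1OCc1ccccc1
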